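Readings and results are simulated with made-up constants; noise was put on by code.

At early times the coupling partner turns starting material into single product, which decays to over-reaction product, while partner and single product also exchange reversibly with double product and released group.

| setting | epsilon | delta | beta | teal | blue | green |
|---|---|---|---|---|---|---|
| starting material | 0.50 mM | 0.50 mM | 0.50 mM | 0.50 mM | 0.50 mM | 0.50 mM |
| coupling partner | 0.64 equiv | 0.72 equiv | 1.1 equiv | 0.500 equiv | 0.800 equiv | 1.00 equiv |
| remark | run made earlier | run made earlier | run made earlier |  |  |  |
| time |  |  |  | 6.0 min | 6.0 min | 6.0 min |

- epsilon (time / min: single product / %): 0.333: 59.1; 0.833: 58.7; 2.00: 55.9; 4.00: 50.2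
- delta (time / min: single product / %): 1.00: 65.5; 2.00: 62.6; 3.00: 59.2; 4.00: 56.5
- beta (time / min: single product / %): 0.333: 84.2; 0.833: 86.0; 2.00: 83.3; 4.00: 75.5

(standard deviation of a reading: 0.3 percentage points)

* amount of single product at the end, in percent of the starting material charged, for each flask in turn (teal, blue, green)

The ladder of time scales starts with coupling. By 0.333 min, the epsilon flask already reads 59.1 %, or 0.923 of what its partner charge can give, so this rung is a matter of a fraction of a minute. Below one equivalent the partner is the limiting reagent, and the coupling step turns one partner into one single product. This suggests a survival constant k: the first-order rate constant at which the partner's charge, counted as single product from time zero, is lost. It is read, with the scatter of the readings, from the last reading of the epsilon and delta runs: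

epsilon: k = ln(charge / reading) / time = 0.0607 min⁻¹
delta: k = 0.0606 min⁻¹

The next rung is a transient shortfall. Against this curve, the epsilon readings lie 3.6 percentage points low at 0.333 min but 0.78 points low at 2.00 min, a smaller gap. The last rung is the decay, with a read half-life of 11.4 min, longer than the 6.0 min run. The reckoning made here multiplies each charge by one survival fraction:

survival at the end = exp(−k t) = 0.695
teal: 34.7 %
blue: 55.6 %
green: 69.5 %

The forecast differs, giving 35.8 %, 56 % and 62.5 %: “All three runs give k ≈ 0.05 /min, so 6 min retains about 0.74 of the initial level.”

The flasks give 35.0 % for teal, 56.3 % for blue and 69.0 % for green.

    single product → over-reaction product (k = 0.00100 s⁻¹)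
    coupling partner + single product ⇌ double product + released group (K = 1.40, k = 31.0 M⁻¹ s⁻¹)
    starting material + coupling partner → single product + released group (k = 730 M⁻¹ s⁻¹)

In teal at 6.00 min, single product is made at 0.0369 of the rate at which it is used up, each step taken net, and the end yield over the charge is 0.700 against the survival fraction 0.695. Carried to green, the same k on the full charge gives 69.5 %, and green stands at 69.0 % with over-reaction product at 27.9 %.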